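**Retrosynthetic overview**
- Target 16 ⇐ diketone 15 by a singlet-oxygen ene reaction on the C8(=O)–CH2–CH=CMe2 unit (last step).
- 15 ⇐ enone ester 12: the oxirane is the second ring formed, by hydroxyl-directed epoxidation of the Δ3 olefin after 1,2-reduction, then oxidation back to the ketone.
- 12 ⇐ acyclic keto-aldehyde 10: the carbocycle is the first ring formed, by C1–C6 closure in a catalytic asymmetric intramolecular glyoxal-ene reaction with loss of H from C14 (sets C1, C6 and the 7(14)-ene).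
- 10 ⇐ vinyl iodide 8 + ethyl diethoxyacetate; 8 ⇐ alkynol 6 + allylic bromide 3 + MeMgBr (both Z olefins come from alkynes).

Assumption: bisabolane numbering is used (C1 = O-acyl carbon, C2 = ring ketone, C3/C4 = epoxide, C6 = ring CH, C7(=C14), C8 = side-chain ketone, C11 = OOH carbon); the presumed biosynthesis is C1–C6 closure of a farnesyl-type chain with loss of H-14, epoxidation of the Δ3 olefin and an ene reaction of O2; C8 is carried as an uncontrolled carbinol centre (both epimers) from 6 to 14 and becomes a ketone in step 10.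

**Route**

Step 1
Reactants: 1 but-2-yn-1-ol
Product: 2 (2Z)-3-iodobut-2-en-1-ol
Conditions: Red-Al, Et2O, 0 °C → rt; then I2, THF, −78 °C
Reagents that add atoms: iodine, II
Why: Hydroxyl-directed trans-hydroalumination puts Al on C3 cis to CH2O and iodinolysis with retention gives the Z-vinyl iodide (I cis to CH2OH) that later becomes the 3Z olefin.

Step 2
Reactants: 2 (2Z)-3-iodobut-2-en-1-ol
Product: 3 (2Z)-1-bromo-3-iodobut-2-ene
Conditions: CBr4, PPh3, CH2Cl2, 0 °C
Reagents that add atoms: carbon tetrabromide, BrC(Br)(Br)Br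
Why: Appel bromination of the primary allylic alcohol is an SN2 process that leaves the olefin geometry untouched.

Step 3
Reactants: 4 4-methylpent-3-en-1-ol
Product: 6 6-methylhept-5-en-1-yn-3-ol (racemic), via 4-methylpent-3-enal 5 (not isolated)
Conditions: (COCl)2, DMSO, Et3N, CH2Cl2, −78 °C; then HC≡CMgBr, THF, −78 → 0 °C
Reagents that add atoms: ethynylmagnesium bromide, C#C[Mg]Br
Why: Swern oxidation gives the isomerisation-prone β,γ-unsaturated aldehyde, which is trapped in the same flask by 1,2-addition of the alkynyl Grignard reagent (one-pot Swern/Grignard); the new carbinol centre is left racemic because it ends as the C8 ketone.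

Step 4
Reactants: 6 6-methylhept-5-en-1-yn-3-ol; 3 (2Z)-1-bromo-3-iodobut-2-ene
Product: 8 triethyl{[(6Z,9Z)-10-iodo-2,6-dimethylundeca-2,6,9-trien-5-yl]oxy}silane (racemic), via (6Z,9Z)-10-iodo-2,6-dimethylundeca-2,6,9-trien-5-ol 7 (not isolated)
Conditions: MeMgBr (2.2 equiv), CuI (10 mol %), Et2O, −10 °C → rt; then 3, −20 → 0 °C; then TESOTf, 0 °C
Reagents that add atoms: methylmagnesium bromide, C[Mg]Br; triethylsilyl trifluoromethanesulfonate, CC[Si](CC)(CC)OS(=O)(=O)C(F)(F)F
Why: Copper-catalysed alkoxide-directed anti-carbomagnesiation (Duboudin reaction) adds methyl to the internal alkyne carbon and leaves Mg on the terminal carbon cis to the carbinol, so copper-catalysed SN2 allylation by 3 (vinyl iodide untouched) fixes the 6Z geometry (C5 cis to C8, the C14 methyl trans to C5) and the magnesium alkoxide is silylated in situ.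

Step 5
Reactants: 8 triethyl{[(6Z,9Z)-10-iodo-2,6-dimethylundeca-2,6,9-trien-5-yl]oxy}silane
Product: 9 (3Z,6Z)-1,1-diethoxy-3,7,11-trimethyl-8-(triethylsilyloxy)dodeca-3,6,10-trien-2-one
Conditions: t-BuLi (2.1 equiv), Et2O, −78 °C; then (EtO)2CHCO2Et, −78 °C
Reagents that add atoms: ethyl diethoxyacetate, CCOC(=O)C(OCC)OCC
Why: Iodine–lithium exchange proceeds with retention of the Z geometry and the vinyllithium acylates the α,α-dialkoxy ester once (chelated tetrahedral intermediate), installing C2 as ketone and C1 as masked aldehyde.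

Step 6
Reactants: 9 (3Z,6Z)-1,1-diethoxy-3,7,11-trimethyl-8-(triethylsilyloxy)dodeca-3,6,10-trien-2-one
Product: 10 (3Z,6Z)-3,7,11-trimethyl-2-oxo-8-(triethylsilyloxy)dodeca-3,6,10-trienal
Conditions: TESOTf, 2,6-lutidine, CH2Cl2, 0 °C; then H2O
Reagents that add atoms: water, O
Why: Silyl triflate/lutidine acetal cleavage through a pyridinium intermediate unmasks the aldehyde under non-acidic conditions that spare the TES ether, the Z-enone and the skipped diene and provide no acid for a racemic background cyclisation.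

Step 7
Reactants: 10 (3Z,6Z)-3,7,11-trimethyl-2-oxo-8-(triethylsilyloxy)dodeca-3,6,10-trienal
Product: 12 (1S,6S)-3-methyl-6-[6-methyl-3-(triethylsilyloxy)hepta-1,5-dien-2-yl]-2-oxocyclohex-3-en-1-yl (2E)-2-methylbut-2-enoate (both epimers at the silyloxy carbon), via (5S,6S)-6-hydroxy-2-methyl-5-[6-methyl-3-(triethylsilyloxy)hepta-1,5-dien-2-yl]cyclohex-2-en-1-one 11 (not isolated)
Conditions: [Cu((S,S)-t-Bu-box)](SbF6)2 (10 mol %), 4 Å MS, CH2Cl2, −40 → −10 °C; then pyridine, DMAP (cat.), tigloyl chloride, 0 °C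
Reagents that add atoms: tigloyl chloride [(2E)-2-methylbut-2-enoyl chloride], C/C=C(\C)C(Cl)=O
Why: Proposed new method: two-point binding of the 1,2-dicarbonyl to the C2-symmetric Cu(II) Lewis acid exposes the Si face of aldehyde C1 to the 6Z olefin, which closes C1–C6 through a chair-like type-I carbonyl-ene transition state with the C1 oxygen and C7 pseudo-equatorial (1,6-trans) while the C14 methyl, trans to C5, passes its hydrogen to the aldehyde oxygen to give the 7(14)-ene, the closest known reactions being Cu(II)–bis(oxazoline) glyoxylate-ene reactions and the Lewis-acid neral → isopiperitenol cyclisation, and the resulting α-ketol is acylated in the same flask.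

Step 8
Reactants: 12 (1S,6S)-3-methyl-6-[6-methyl-3-(triethylsilyloxy)hepta-1,5-dien-2-yl]-2-oxocyclohex-3-en-1-yl (2E)-2-methylbut-2-enoate
Product: 13 (1S,2S,6S)-2-hydroxy-3-methyl-6-[6-methyl-3-(triethylsilyloxy)hepta-1,5-dien-2-yl]cyclohex-3-en-1-yl (2E)-2-methylbut-2-enoate
Conditions: NaBH4, CeCl3·7H2O, MeOH, −78 °C
Reagents that add atoms: none
Why: Luche 1,2-reduction with axial hydride delivery gives the pseudo-equatorial C2 alcohol, trans to the C1 ester and cis to the C6 side chain (as in carvone → cis-carveol).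

Step 9
Reactants: 13 (1S,2S,6S)-2-hydroxy-3-methyl-6-[6-methyl-3-(triethylsilyloxy)hepta-1,5-dien-2-yl]cyclohex-3-en-1-yl (2E)-2-methylbut-2-enoate
Product: 14 (1R,2R,3S,4S,6S)-2-hydroxy-1-methyl-4-[6-methyl-3-(triethylsilyloxy)hepta-1,5-dien-2-yl]-7-oxabicyclo[4.1.0]heptan-3-yl (2E)-2-methylbut-2-enoate
Conditions: VO(acac)2 (5 mol %), t-BuOOH (decane), CH2Cl2, 0 °C → rt
Reagents that add atoms: tert-butyl hydroperoxide, CC(C)(C)OO
Why: Vanadium-catalysed hydroxyl-directed epoxidation delivers oxygen to the Δ3 olefin syn to the C2 hydroxyl (cis to the side chain, trans to the ester) and leaves the silyl-ether, isolated and ester-conjugated olefins untouched.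

Step 10
Reactants: 14 (1R,2R,3S,4S,6S)-2-hydroxy-1-methyl-4-[6-methyl-3-(triethylsilyloxy)hepta-1,5-dien-2-yl]-7-oxabicyclo[4.1.0]heptan-3-yl (2E)-2-methylbut-2-enoate
Product: 15 (1S,3S,4S,6S)-1-methyl-4-(6-methyl-3-oxohepta-1,5-dien-2-yl)-2-oxo-7-oxabicyclo[4.1.0]heptan-3-yl (2E)-2-methylbut-2-enoate
Conditions: IBX (5 equiv), DMSO, rt
Reagents that add atoms: none
Why: IBX in DMSO cleaves the triethylsilyl ether and oxidises both the freed allylic C8 alcohol and the C2 epoxy alcohol to ketones (one-pot oxidative desilylation/oxidation under near-neutral conditions that do not conjugate the β,γ-enone), which also erases the uncontrolled C8 centre.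

Step 11
Reactants: 15 (1S,3S,4S,6S)-1-methyl-4-(6-methyl-3-oxohepta-1,5-dien-2-yl)-2-oxo-7-oxabicyclo[4.1.0]heptan-3-yl (2E)-2-methylbut-2-enoate
Product: 16 (1S,3S,4S,6S)-4-[(4E)-6-hydroperoxy-6-methyl-3-oxohepta-1,4-dien-2-yl]-1-methyl-2-oxo-7-oxabicyclo[4.1.0]heptan-3-yl (2E)-2-methylbut-2-enoate (CNP0284595.1)
Conditions: O2, hν (visible), TPP (cat.), CH2Cl2, 0 °C
Reagents that add atoms: oxygen, O=O
Why: Schenck ene reaction of singlet oxygen with the β,γ-unsaturated ketone abstracts a C9 hydrogen α to the carbonyl and places O2 on C11, giving the conjugated E-γ-hydroperoxy enone, while the enone and tiglate olefins are too electron-poor to react.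

**Compound list**
1 | but-2-yn-1-ol | CC#CCO | starting material
2 | (2Z)-3-iodobut-2-en-1-ol | C/C(I)=C/CO | intermediate
3 | (2Z)-1-bromo-3-iodobut-2-ene | C/C(I)=C/CBr | intermediate
4 | 4-methylpent-3-en-1-ol | CC(C)=CCCO | starting material
5 | 4-methylpent-3-enal | CC(C)=CCC=O | intermediate
6 | 6-methylhept-5-en-1-yn-3-ol (racemic) | C#CC(O)CC=C(C)C | intermediate
7 | (6Z,9Z)-10-iodo-2,6-dimethylundeca-2,6,9-trien-5-ol (racemic) | C/C(I)=C/C/C=C(/C)C(O)CC=C(C)C | intermediate
8 | triethyl{[(6Z,9Z)-10-iodo-2,6-dimethylundeca-2,6,9-trien-5-yl]oxy}silane (racemic) | C/C(I)=C/C/C=C(/C)C(CC=C(C)C)O[Si](CC)(CC)CC | intermediate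
9 | (3Z,6Z)-1,1-diethoxy-3,7,11-trimethyl-8-(triethylsilyloxy)dodeca-3,6,10-trien-2-one | CCOC(OCC)C(=O)/C(C)=C\C/C=C(/C)C(CC=C(C)C)O[Si](CC)(CC)CC | intermediate
10 | (3Z,6Z)-3,7,11-trimethyl-2-oxo-8-(triethylsilyloxy)dodeca-3,6,10-trienal | O=CC(=O)/C(C)=C\C/C=C(/C)C(CC=C(C)C)O[Si](CC)(CC)CC | intermediate
11 | (5S,6S)-6-hydroxy-2-methyl-5-[6-methyl-3-(triethylsilyloxy)hepta-1,5-dien-2-yl]cyclohex-2-en-1-one | C=C(C(CC=C(C)C)O[Si](CC)(CC)CC)[C@@H]1CC=C(C)C(=O)[C@H]1O | intermediate
12 | (1S,6S)-3-methyl-6-[6-methyl-3-(triethylsilyloxy)hepta-1,5-dien-2-yl]-2-oxocyclohex-3-en-1-yl (2E)-2-methylbut-2-enoate | C=C(C(CC=C(C)C)O[Si](CC)(CC)CC)[C@@H]1CC=C(C)C(=O)[C@H]1OC(=O)/C(C)=C/C | intermediate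
13 | (1S,2S,6S)-2-hydroxy-3-methyl-6-[6-methyl-3-(triethylsilyloxy)hepta-1,5-dien-2-yl]cyclohex-3-en-1-yl (2E)-2-methylbut-2-enoate | C=C(C(CC=C(C)C)O[Si](CC)(CC)CC)[C@@H]1CC=C(C)[C@H](O)[C@H]1OC(=O)/C(C)=C/C | intermediate
14 | (1R,2R,3S,4S,6S)-2-hydroxy-1-methyl-4-[6-methyl-3-(triethylsilyloxy)hepta-1,5-dien-2-yl]-7-oxabicyclo[4.1.0]heptan-3-yl (2E)-2-methylbut-2-enoate | C=C(C(CC=C(C)C)O[Si](CC)(CC)CC)[C@@H]1C[C@@H]2O[C@]2(C)[C@H](O)[C@H]1OC(=O)/C(C)=C/C | intermediate
15 | (1S,3S,4S,6S)-1-methyl-4-(6-methyl-3-oxohepta-1,5-dien-2-yl)-2-oxo-7-oxabicyclo[4.1.0]heptan-3-yl (2E)-2-methylbut-2-enoate | C=C(C(=O)CC=C(C)C)[C@@H]1C[C@@H]2O[C@]2(C)C(=O)[C@H]1OC(=O)/C(C)=C/C | intermediate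
16 | (1S,3S,4S,6S)-4-[(4E)-6-hydroperoxy-6-methyl-3-oxohepta-1,4-dien-2-yl]-1-methyl-2-oxo-7-oxabicyclo[4.1.0]heptan-3-yl (2E)-2-methylbut-2-enoate | C=C(C(=O)/C=C/C(C)(C)OO)[C@@H]1C[C@@H]2O[C@]2(C)C(=O)[C@H]1OC(=O)/C(C)=C/C | target

**Totals**
Total step count: 11. Longest linear sequence: 10 steps (1 → 2 → 3 → 8 → 9 → 10 → 12 → 13 → 14 → 15 → 16).

**Three steps most likely to fail, with fallbacks**

The ene closure of step 7 is the riskiest: the allylic silyloxy group deactivates the olefin, C8–H instead of C14–H may be lost, and the facial control is unproven. The fallback ends the closure with silicon instead of hydrogen transfer. It sets out from 6 and 3: carbomagnesiation of 6 with Me3SiCH2MgCl/CuI, allylation with 3 and silylation give triethyl{[(6E,9Z)-10-iodo-2-methyl-6-[(trimethylsilyl)methyl]undeca-2,6,9-trien-5-yl]oxy}silane F1. Iodine–lithium exchange and acylation with the magnesium alkoxide of 2-hydroxy-N-methoxy-N-methylacetamide give (3Z,6E)-1-hydroxy-3,11-dimethyl-8-(triethylsilyloxy)-7-[(trimethylsilyl)methyl]dodeca-3,6,10-trien-2-one F2. Dess–Martin oxidation gives (3Z,6E)-3,11-dimethyl-2-oxo-8-(triethylsilyloxy)-7-[(trimethylsilyl)methyl]dodeca-3,6,10-trienal F3. An enantioselective intramolecular Hosomi–Sakurai reaction (Sc(OTf)3/(S,S)-Ph-pybox, CH2Cl2, −40 °C) then closes C1–C6 with loss of the silyl group from C14, and the fallback comes back to the route at 11, which is acylated to 12 as before.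

The three-component coupling of step 4 may fail because anti-carbomagnesiation of a secondary propargylic alcohol can be sluggish and the allylation may give SN2′ product. The fallback makes the 6Z olefin by olefination and sets out from 6 and 3. Alkynol 6 is silylated to 6-methyl-3-(triethylsilyloxy)hept-5-en-1-yne F4 and hydrated (Au(I), wet MeOH) to 6-methyl-3-(triethylsilyloxy)hept-5-en-2-one F5. Bromide 3 is homologated with Ph3P=CH2 to [(3Z)-4-iodopent-3-en-1-yl]triphenylphosphonium bromide F6. A salt-free Wittig reaction of the ylide of F6 with F5 (Z-selective olefination of an α-alkoxy ketone, the ylide carbon chain ending cis to the oxygenated carbon) comes back to the route at 8.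

The unmasking of step 6 may fail because an α-keto acetal ionises reluctantly and the free vinylglyoxal can isomerise or cyclise. The fallback brings C1 in at the alcohol level and sets out from 8: the vinyllithium from 8 is acylated with the magnesium alkoxide of 2-hydroxy-N-methoxy-N-methylacetamide to give (3Z,6Z)-1-hydroxy-3,7,11-trimethyl-8-(triethylsilyloxy)dodeca-3,6,10-trien-2-one F7, and buffered Dess–Martin oxidation of this α-ketol comes back to the route at 10.

Further compounds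
F1 | step 7 | triethyl{[(6E,9Z)-10-iodo-2-methyl-6-[(trimethylsilyl)methyl]undeca-2,6,9-trien-5-yl]oxy}silane | C/C(I)=C/C/C=C(/C[Si](C)(C)C)C(CC=C(C)C)O[Si](CC)(CC)CC
F2 | step 7 | (3Z,6E)-1-hydroxy-3,11-dimethyl-8-(triethylsilyloxy)-7-[(trimethylsilyl)methyl]dodeca-3,6,10-trien-2-one | OCC(=O)/C(C)=C\C/C=C(/C[Si](C)(C)C)C(CC=C(C)C)O[Si](CC)(CC)CC
F3 | step 7 | (3Z,6E)-3,11-dimethyl-2-oxo-8-(triethylsilyloxy)-7-[(trimethylsilyl)methyl]dodeca-3,6,10-trienal | O=CC(=O)/C(C)=C\C/C=C(/C[Si](C)(C)C)C(CC=C(C)C)O[Si](CC)(CC)CC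
F4 | step 4 | 6-methyl-3-(triethylsilyloxy)hept-5-en-1-yne | C#CC(CC=C(C)C)O[Si](CC)(CC)CC
F5 | step 4 | 6-methyl-3-(triethylsilyloxy)hept-5-en-2-one | CC(=O)C(CC=C(C)C)O[Si](CC)(CC)CC
F6 | step 4 | [(3Z)-4-iodopent-3-en-1-yl]triphenylphosphonium bromide | C/C(I)=C/CC[P+](c1ccccc1)(c1ccccc1)c1ccccc1.[Br-]
F7 | step 6 | (3Z,6Z)-1-hydroxy-3,7,11-trimethyl-8-(triethylsilyloxy)dodeca-3,6,10-trien-2-one | OCC(=O)/C(C)=C\C/C=C(/C)C(CC=C(C)C)O[Si](CC)(CC)CC
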